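At 15.0 h, the last row of the dawn run, 41.0% of the starting material is left, and east is the same charge carried on to 25 h.

| flask | starting material | coupling partner | capture agent | free catalyst | remark | time |
|---|---|---|---|---|---|---|
| dawn | 0.050 M | 0.0475 M | 0.015 M | 3.6 mM | run made earlier |  |
| autumn | 0.075 M | 0.0475 M | 0.015 M | 3.6 mM | run made earlier |  |
| west | 0.050 M (fed, over 20.0 h) | 0.0475 M | 0.0150 M | 3.6 mM | all but starting material at the start; starting material goes in evenly over 20.0 h, the run ends at 25 h | 25 h |
| south | 0.050 M | 0.0475 M | 0.0150 M | 3.6 mM | one stirred flow tank at steady state, fed with the mixture as stated, mean residence time 25 h |  |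
| south-west | 0.050 M | 0.0475 M (fed, over 20.0 h) | 0.0150 M | 3.6 mM | a stirred flask in which coupling partner is dosed at a steady rate over 20.0 h without added volume, worked up at 25 h | 25 h |
| east | 0.050 M | 0.0475 M | 0.0150 M | 3.6 mM | everything together in a closed stirred flask, run for 25 h | 25 h |

| run | time / h | target / % | starting material / % |
|---|---|---|---|
| dawn | 3.00 | 10.8 | 83.7 |
| dawn | 6.00 | 23.2 | 72.3 |
| dawn | 10.0 | 38.7 | 57.7 |
| dawn | 12.0 | 44.5 | 52.9 |
| dawn | 15.0 | 54.8 | 41.0 |
| autumn | 0.417 | 0.1 | 96.7 |
| autumn | 0.833 | 1.3 | 95.4 |
| autumn | 1.33 | 2.7 | 93.2 |
| autumn | 2.50 | 7.0 | 90.1 |
| autumn | 5.00 | 13.4 | 82.5 |

(standard deviation of a reading: 0.5 percentage points)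

1. the set-up with the highest amount of target at the outlet or at the end, in percent of the starting material put in ("none" if the first two lie within 2 percentage points) (west / south / south-west / east / none)
2. amount of target at the outlet or at the end, in percent of the starting material put in, west
3. amount of target at the outlet or at the end, in percent of the starting material put in, south
4. amount of target at the outlet or at the end, in percent of the starting material put in, south-west
5. amount of target at the outlet or at the end, in percent of the starting material put in, east

- the stated concentrations are those of everything mixed, before any reaction; amounts are the same in each set-up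
- the numbers in the tables scatter by 0.5 percentage points (one standard deviation)
- steps thought possible: catalyst intermediate B -> free catalyst + target; catalyst intermediate A + capture agent -> trapped intermediate; coupling partner + free catalyst <-> catalyst intermediate A; starting material + catalyst intermediate A -> catalyst intermediate B
- the feed brings no volume worth counting
- the earlier runs were made in a closed, stirred flask

I read the fractions left. The coupling partner is the limiting reagent. Counting one partner for each starting material lost, I reckon that autumn has used 27.6% of its partner by 5.00 h and dawn 29.2% by 6.00 h, so the rate rises less than the charge of starting material. I therefore tie the decay to the partner, and in dawn, where the charges lie close, I take its fraction left to follow that of the starting material.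

I define the fraction-left constant as the logarithm of one over the fraction left, divided by the time. The last dawn row gives 0.0594 h⁻¹, the row at 3.00 h gives 0.0593 h⁻¹, and the row at 6.00 h gives 0.0541 h⁻¹.

For first-order decay at fixed catalyst, a closed flask keeps e to the minus constant times time, and a stirred tank keeps one over one plus constant times residence time. So I reckon east keeps 22.6% and south 40.2%. With the partner arriving evenly, I reckon that south-west keeps 43.5% of its partner. For west, where the starting material arrives late, I give no number. I expect east to lead.

The forecast says “so the rate is near zero order”, and it names east, with 50% for west, 57% for south, 71% for south-west and 74% for east. It differs from me on south-west, where it has 71% of target and I have 56.5% of the partner gone.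

The flasks give 55.2% in west, 60.3% in south, 61.8% in south-west and 77.6% in east, so east leads.

    catalyst intermediate B → free catalyst + target (k = 0.0127 min⁻¹)
    catalyst intermediate A + capture agent → trapped intermediate (k = 0.329 M⁻¹ min⁻¹)
    coupling partner + free catalyst ⇌ catalyst intermediate A (K = 57.0 M⁻¹, k = 1.08 M⁻¹ min⁻¹)
    starting material + catalyst intermediate A → catalyst intermediate B (k = 15.3 M⁻¹ min⁻¹)

East keeps 20% of its starting material, so its constant reads 0.0644 h⁻¹ against my 0.0594 h⁻¹. At 25.0 h in east, catalyst intermediate A has a half-life of 0.075 h by its step to catalyst intermediate B, shorter than the 0.91 h of catalyst intermediate B by its step to target. At that moment east holds 2.26% of its catalyst as catalyst intermediate A and 30.6% as catalyst intermediate B, with 53.0% free and 14.1% trapped. For the neighbour of east with 0.0014 M of free catalyst, my constant scaled by the catalyst charge reckons 56.1% of the starting material left, and that flask holds 62%.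

Readings and results were computed with made-up constants; scatter was added.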